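**Retrosynthetic overview**

1. Feature: with the ring numbered O1, C2 (aryl carbon trans to its CH2OH neighbour), C3, C4, C5 (aryl carbon cis to its CH2OH neighbour), the C2–H bond is both benzylic and α to O1 and stands 1,5 to C3, whose CH2OH arm can be carried as a carbene-stabilising methyl ester.
2. Target ⇐ hydrogenolysis of two aryl benzyl ethers, desilylation and ester reduction ⇐ methyl 2,5-cis-diaryl-4-(silyloxymethyl)tetrahydrofuran-3-carboxylate.
3. C2–C3 disconnection, which also opens the only ring (the tetrahydrofuran, formed once and late): dirhodium carbene 1,5 C–H insertion of an acyclic α-diazo ester into the benzylic CH2 of a vanillyl-type ether on the C5 oxygen.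
4. Diazo ester ⇐ methyl ester (deacylative diazo transfer) ⇐ terminal alkene (cleavage, oxidation, esterification) ⇐ O-benzylation of the C5 hydroxyl with a vanillyl-type trichloroacetimidate.
5. C4–C5 disconnection: auxiliary-controlled anti-aldol of an N-(4-pentenoyl)oxazolidinone with O-benzylvanillin, which sets both carried stereocentres.

Key step: step 11

Remark on the chemistry: Ar = 4-(benzyloxy)-3-methoxyphenyl throughout; the ring locants O1 and C2–C5 defined above are also used for the acyclic precursors.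
Assumption: the MgCl2-catalysed anti-aldol of step 2 is taken to follow the chelated (Z)-enolate sense (new C–C bond on the enolate face away from the 4-benzyl group, the same α-sense as alkylations of these imides), which makes the (R)-auxiliary the correct one; were the sense the opposite, the (S)-auxiliary would be used and nothing else would change.

**Route**

Step 1
Reactants: 1 4-pentenoyl chloride; 2 (R)-4-benzyl-2-oxazolidinone
Product: 3 (R)-4-benzyl-3-(pent-4-enoyl)oxazolidin-2-one
Conditions: Et3N, DMAP (10 mol %), CH2Cl2, 0 → 23 °C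
Reagents that add atoms: none
Why: DMAP-catalysed N-acylation of the oxazolidinone by the acid chloride (acyl transfer) is routine and creates no stereocentre.

Step 2
Reactants: 3 (R)-4-benzyl-3-(pent-4-enoyl)oxazolidin-2-one; 4 4-(benzyloxy)-3-methoxybenzaldehyde (O-benzylvanillin)
Product: 6 (R)-4-benzyl-3-[(2S)-2-[(R)-Ar(hydroxy)methyl]pent-4-enoyl]oxazolidin-2-one, via trimethylsilyl ether 5 (not isolated)
Conditions: MgCl2 (10 mol %), Et3N, Me3SiCl, EtOAc, 23 °C; then 1 M aq. HCl, THF, 0 °C
Reagents that add atoms: none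
Why: In the Evans MgCl2-catalysed direct anti-aldol, soft enolisation gives the chelated (Z)-magnesium enolate, the non-enolisable aryl aldehyde adds through a boat transition state on the face away from the 4-benzyl group so that the α-carbon becomes (S) and the carbinol carbon (R) (anti), Me3SiCl traps the aldolate to turn the magnesium over, and the cold dilute acid removes the silyl group.

Step 3
Reactants: 6 (R)-4-benzyl-3-[(2S)-2-[(R)-Ar(hydroxy)methyl]pent-4-enoyl]oxazolidin-2-one
Product: 7 (1R,2R)-1-Ar-2-(prop-2-en-1-yl)propane-1,3-diol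
Conditions: LiBH4, MeOH (1 equiv), THF, 0 °C
Reagents that add atoms: none
Why: Reductive cleavage of the N-acyl oxazolidinone by LiBH4 reduces the exocyclic carbonyl to the primary alcohol without enolisation, so both stereocentres are kept and the auxiliary is released for recovery.

Step 4
Reactants: 7 (1R,2R)-1-Ar-2-(prop-2-en-1-yl)propane-1,3-diol
Product: 8 (1R,2R)-1-Ar-2-{[(tert-butyldimethylsilyl)oxy]methyl}pent-4-en-1-ol
Conditions: TBSCl (1.05 equiv), imidazole, CH2Cl2, 0 °C
Reagents that add atoms: tert-butyldimethylsilyl chloride, CC(C)(C)[Si](C)(C)Cl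
Why: Sterically controlled silylation picks the primary hydroxyl over the hindered secondary benzylic one and touches no stereocentre.

Step 5
Reactants: 9 [4-(benzyloxy)-3-methoxyphenyl]methanol (O-benzylvanillyl alcohol)
Product: 10 4-(benzyloxy)-3-methoxybenzyl 2,2,2-trichloroacetimidate
Conditions: Cl3CCN, DBU (10 mol %), CH2Cl2, 0 °C; used at once
Reagents that add atoms: trichloroacetonitrile, N#CC(Cl)(Cl)Cl
Why: Base-catalysed addition of a benzylic alcohol to trichloroacetonitrile (imidate formation) is general for electron-rich benzyl alcohols.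

Step 6
Reactants: 8 (1R,2R)-1-Ar-2-{[(tert-butyldimethylsilyl)oxy]methyl}pent-4-en-1-ol; 10 4-(benzyloxy)-3-methoxybenzyl 2,2,2-trichloroacetimidate
Product: 11 tert-butyl{[(2R)-2-[(R)-Ar{[4-(benzyloxy)-3-methoxybenzyl]oxy}methyl]pent-4-en-1-yl]oxy}dimethylsilane
Conditions: 10 (1.5 equiv), PPTS (10 mol %), CH2Cl2, 0 → 23 °C
Reagents that add atoms: none
Why: In this acid-catalysed trichloroacetimidate O-benzylation the very electron-rich imidate ionises under PPTS far more easily than the substrate C–O bond, only the O–H bond of 8 reacts so both stereocentres are retained, and the silyl ether cannot migrate as it might under alkoxide conditions.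

Step 7
Reactants: 11 tert-butyl{[(2R)-2-[(R)-Ar{[4-(benzyloxy)-3-methoxybenzyl]oxy}methyl]pent-4-en-1-yl]oxy}dimethylsilane
Product: 12 (3R,4R)-4-Ar-4-{[4-(benzyloxy)-3-methoxybenzyl]oxy}-3-{[(tert-butyldimethylsilyl)oxy]methyl}butanal
Conditions: OsO4 (2 mol %), NaIO4, 2,6-lutidine, dioxane/H2O (3:1), 23 °C
Reagents that add atoms: osmium tetroxide, O=[Os](=O)(=O)=O (catalytic oxygen carrier); sodium periodate, [Na+].[O-]I(=O)(=O)=O (stoichiometric oxygen source)
Why: Lemieux–Johnson oxidative cleavage (dihydroxylation, then periodate glycol cleavage, lutidine-buffered) acts on the only alkene and spares the electron-rich arenes and benzylic ethers that ozone would attack.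

Step 8
Reactants: 12 (3R,4R)-4-Ar-4-{[4-(benzyloxy)-3-methoxybenzyl]oxy}-3-{[(tert-butyldimethylsilyl)oxy]methyl}butanal
Product: 13 (3R,4R)-4-Ar-4-{[4-(benzyloxy)-3-methoxybenzyl]oxy}-3-{[(tert-butyldimethylsilyl)oxy]methyl}butanoic acid
Conditions: NaClO2, NaH2PO4, 2-methyl-2-butene, t-BuOH/H2O, 0 → 23 °C
Reagents that add atoms: sodium chlorite, [Na+].[O-]Cl=O
Why: Pinnick oxidation with a hypochlorite scavenger converts the aldehyde into the acid under buffered conditions that neither epimerise the β-stereocentre nor chlorinate the arenes.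

Step 9
Reactants: 13 (3R,4R)-4-Ar-4-{[4-(benzyloxy)-3-methoxybenzyl]oxy}-3-{[(tert-butyldimethylsilyl)oxy]methyl}butanoic acid
Product: 14 methyl (3R,4R)-4-Ar-4-{[4-(benzyloxy)-3-methoxybenzyl]oxy}-3-{[(tert-butyldimethylsilyl)oxy]methyl}butanoate
Conditions: MeI, K2CO3, DMF, 23 °C
Reagents that add atoms: iodomethane, CI
Why: SN2 O-methylation of the carboxylate is mild and leaves the silyl and benzyl-type ethers alone.

Step 10
Reactants: 14 methyl (3R,4R)-4-Ar-4-{[4-(benzyloxy)-3-methoxybenzyl]oxy}-3-{[(tert-butyldimethylsilyl)oxy]methyl}butanoate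
Product: 16 methyl (3R,4R)-4-Ar-4-{[4-(benzyloxy)-3-methoxybenzyl]oxy}-3-{[(tert-butyldimethylsilyl)oxy]methyl}-2-diazobutanoate, via trifluoroacetyl ester 15 (not isolated)
Conditions: LiN(SiMe3)2, THF, −78 °C; CF3CO2CH2CF3, −78 °C; aq. NH4Cl work-up; then 4-acetamidobenzenesulfonyl azide (p-ABSA), Et3N, H2O (1 equiv), MeCN, 23 °C
Reagents that add atoms: 4-acetamidobenzenesulfonyl azide, CC(=O)Nc1ccc(cc1)S(=O)(=O)N=[N+]=[N-]
Why: In this Danheiser-type deacylative diazo transfer, Claisen C-trifluoroacetylation of the lithium ester enolate turns C3 into a 1,3-dicarbonyl carbon, Regitz diazo transfer then expels the trifluoroacetyl group as the N-sulfonyl amide, and the adjacent C4 centre is not acidic and carries no β-leaving group, so it keeps its configuration.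

Step 11
Reactants: 16 methyl (3R,4R)-4-Ar-4-{[4-(benzyloxy)-3-methoxybenzyl]oxy}-3-{[(tert-butyldimethylsilyl)oxy]methyl}-2-diazobutanoate
Product: 17 methyl (2S,3S,4R,5R)-2,5-bis[4-(benzyloxy)-3-methoxyphenyl]-4-{[(tert-butyldimethylsilyl)oxy]methyl}tetrahydrofuran-3-carboxylate
Conditions: Rh2(O2CCMe3)4 (1 mol %), CH2Cl2, slow addition of 16 at −78 °C, then → 23 °C; crude ester then NaOMe (0.2 equiv), MeOH, 23 °C
Reagents that add atoms: none
Why: Rh2(O2CCMe3)4 (dirhodium tetrapivalate, divalent rhodium) expels N2 from 16 to give an electrophilic rhodium carbene at C3, which inserts through a concerted, hydride-transfer-like three-centre transition state into one C–H bond of the vanillyl-type ether CH2 and so forms the C2–C3 bond; the closest known reaction type is the dirhodium-catalysed 1,5 C–H insertion of α-alkyl-α-diazo esters and α-diazo lactones into ether and benzyl ether α-C–H bonds, which gives tetrahydrofurans. The tetrahydrofuran closes in the 1,5 mode through a chair-like six-membered array C3–C4–C5–O1–C2–H. C2 is set by the existing C5 centre: in that array the two aryl groups lie pseudoequatorial on either side of O1 while the C4 CH2OTBS arm takes the pseudoaxial site that faces only the O1 lone pairs, so the hydrogen replaced is the one that leaves the aryl groups 2,5-cis. C3 is set by C2 and C4: the ester should take the position trans to both neighbours during insertion, and because that epimer is also the most stable one, the NaOMe treatment of the crude product (enolate equilibration) converges any 2,3-cis material onto 17. The step needs site selectivity for the C2–H bond over 1,2-hydride shift from C4 and over attack on the C5 aryl ring; this should be secured by the double activation of that bond (benzylic and α to oxygen), by the bulky, electron-rich pivalate ligands with cold slow addition, and by the silyl rather than alkyl ether on the C4 arm, which leaves no second O–CH site 1,5 to the carbene.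

Step 12
Reactants: 17 methyl (2S,3S,4R,5R)-2,5-bis[4-(benzyloxy)-3-methoxyphenyl]-4-{[(tert-butyldimethylsilyl)oxy]methyl}tetrahydrofuran-3-carboxylate
Product: 18 [(2S,3R,4R,5R)-2,5-bis[4-(benzyloxy)-3-methoxyphenyl]-4-{[(tert-butyldimethylsilyl)oxy]methyl}tetrahydrofuran-3-yl]methanol
Conditions: LiAlH4, THF, 0 °C
Reagents that add atoms: none
Why: Hydride reduction of the ester to the primary alcohol is faster than enolisation, so C3 keeps its (already thermodynamic) configuration, and the silyl and benzyl ethers are inert.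

Step 13
Reactants: 18 [(2S,3R,4R,5R)-2,5-bis[4-(benzyloxy)-3-methoxyphenyl]-4-{[(tert-butyldimethylsilyl)oxy]methyl}tetrahydrofuran-3-yl]methanol
Product: 19 [(2S,3R,4R,5R)-2,5-bis[4-(benzyloxy)-3-methoxyphenyl]tetrahydrofuran-3,4-diyl]dimethanol
Conditions: Bu4NF, THF, 23 °C
Reagents that add atoms: none
Why: Fluoride-driven Si–O cleavage frees the second hydroxymethyl group under conditions that are neutral towards the benzylic ring ethers.

Step 14
Reactants: 19 [(2S,3R,4R,5R)-2,5-bis[4-(benzyloxy)-3-methoxyphenyl]tetrahydrofuran-3,4-diyl]dimethanol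
Product: 20 [(2S,3R,4R,5R)-2,5-bis(4-hydroxy-3-methoxyphenyl)tetrahydrofuran-3,4-diyl]dimethanol (target)
Conditions: H2 (1 atm), Pd/C (10 % palladium on carbon), EtOAc, 23 °C, stopped at full debenzylation
Reagents that add atoms: none
Why: Aryl benzyl ethers undergo Pd-catalysed hydrogenolysis much faster than the dialkyl benzylic C–O bonds of the ring, so in neutral EtOAc at 1 atm with close monitoring the tetrahydrofuran and its four stereocentres should survive.

**Compound list**

1 | 4-pentenoyl chloride | C=CCCC(=O)Cl | starting material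
2 | (R)-4-benzyl-2-oxazolidinone | O=C1N[C@H](Cc2ccccc2)CO1 | starting material
3 | (R)-4-benzyl-3-(pent-4-enoyl)oxazolidin-2-one | C=CCCC(=O)N1[C@H](Cc2ccccc2)COC1=O | intermediate
4 | 4-(benzyloxy)-3-methoxybenzaldehyde (O-benzylvanillin) | COc1cc(C=O)ccc1OCc1ccccc1 | starting material
5 | (R)-4-benzyl-3-[(2S)-2-[(R)-[4-(benzyloxy)-3-methoxyphenyl](trimethylsilyloxy)methyl]pent-4-enoyl]oxazolidin-2-one | C[Si](C)(C)O[C@@H](c1ccc(OCc2ccccc2)c(OC)c1)[C@@H](C(=O)N1[C@H](Cc2ccccc2)COC1=O)CC=C | intermediate (not isolated)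
6 | (R)-4-benzyl-3-[(2S)-2-[(R)-[4-(benzyloxy)-3-methoxyphenyl](hydroxy)methyl]pent-4-enoyl]oxazolidin-2-one | O[C@@H](c1ccc(OCc2ccccc2)c(OC)c1)[C@@H](C(=O)N1[C@H](Cc2ccccc2)COC1=O)CC=C | intermediate
7 | (1R,2R)-1-[4-(benzyloxy)-3-methoxyphenyl]-2-(prop-2-en-1-yl)propane-1,3-diol | O[C@@H](c1ccc(OCc2ccccc2)c(OC)c1)[C@@H](CO)CC=C | intermediate
8 | (1R,2R)-1-[4-(benzyloxy)-3-methoxyphenyl]-2-{[(tert-butyldimethylsilyl)oxy]methyl}pent-4-en-1-ol | O[C@@H](c1ccc(OCc2ccccc2)c(OC)c1)[C@@H](CO[Si](C)(C)C(C)(C)C)CC=C | intermediate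
9 | [4-(benzyloxy)-3-methoxyphenyl]methanol (O-benzylvanillyl alcohol) | COc1cc(CO)ccc1OCc1ccccc1 | starting material
10 | 4-(benzyloxy)-3-methoxybenzyl 2,2,2-trichloroacetimidate | COc1cc(COC(=N)C(Cl)(Cl)Cl)ccc1OCc1ccccc1 | intermediate
11 | tert-butyl{[(2R)-2-[(R)-[4-(benzyloxy)-3-methoxyphenyl]{[4-(benzyloxy)-3-methoxybenzyl]oxy}methyl]pent-4-en-1-yl]oxy}dimethylsilane | C=CC[C@H](CO[Si](C)(C)C(C)(C)C)[C@@H](OCc1ccc(OCc2ccccc2)c(OC)c1)c1ccc(OCc2ccccc2)c(OC)c1 | intermediate
12 | (3R,4R)-4-[4-(benzyloxy)-3-methoxyphenyl]-4-{[4-(benzyloxy)-3-methoxybenzyl]oxy}-3-{[(tert-butyldimethylsilyl)oxy]methyl}butanal | O=CC[C@H](CO[Si](C)(C)C(C)(C)C)[C@@H](OCc1ccc(OCc2ccccc2)c(OC)c1)c1ccc(OCc2ccccc2)c(OC)c1 | intermediate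
13 | (3R,4R)-4-[4-(benzyloxy)-3-methoxyphenyl]-4-{[4-(benzyloxy)-3-methoxybenzyl]oxy}-3-{[(tert-butyldimethylsilyl)oxy]methyl}butanoic acid | OC(=O)C[C@H](CO[Si](C)(C)C(C)(C)C)[C@@H](OCc1ccc(OCc2ccccc2)c(OC)c1)c1ccc(OCc2ccccc2)c(OC)c1 | intermediate
14 | methyl (3R,4R)-4-[4-(benzyloxy)-3-methoxyphenyl]-4-{[4-(benzyloxy)-3-methoxybenzyl]oxy}-3-{[(tert-butyldimethylsilyl)oxy]methyl}butanoate | COC(=O)C[C@H](CO[Si](C)(C)C(C)(C)C)[C@@H](OCc1ccc(OCc2ccccc2)c(OC)c1)c1ccc(OCc2ccccc2)c(OC)c1 | intermediate
15 | methyl (3R,4R)-4-[4-(benzyloxy)-3-methoxyphenyl]-4-{[4-(benzyloxy)-3-methoxybenzyl]oxy}-3-{[(tert-butyldimethylsilyl)oxy]methyl}-2-(trifluoroacetyl)butanoate (C2 epimers, partly enolised) | COC(=O)C(C(=O)C(F)(F)F)[C@H](CO[Si](C)(C)C(C)(C)C)[C@@H](OCc1ccc(OCc2ccccc2)c(OC)c1)c1ccc(OCc2ccccc2)c(OC)c1 | intermediate (not isolated)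
16 | methyl (3R,4R)-4-[4-(benzyloxy)-3-methoxyphenyl]-4-{[4-(benzyloxy)-3-methoxybenzyl]oxy}-3-{[(tert-butyldimethylsilyl)oxy]methyl}-2-diazobutanoate | COC(=O)C(=[N+]=[N-])[C@H](CO[Si](C)(C)C(C)(C)C)[C@@H](OCc1ccc(OCc2ccccc2)c(OC)c1)c1ccc(OCc2ccccc2)c(OC)c1 | intermediate
17 | methyl (2S,3S,4R,5R)-2,5-bis[4-(benzyloxy)-3-methoxyphenyl]-4-{[(tert-butyldimethylsilyl)oxy]methyl}tetrahydrofuran-3-carboxylate | COc1cc([C@H]2O[C@@H](c3ccc(OCc4ccccc4)c(OC)c3)[C@@H](CO[Si](C)(C)C(C)(C)C)[C@@H]2C(=O)OC)ccc1OCc1ccccc1 | intermediate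
18 | [(2S,3R,4R,5R)-2,5-bis[4-(benzyloxy)-3-methoxyphenyl]-4-{[(tert-butyldimethylsilyl)oxy]methyl}tetrahydrofuran-3-yl]methanol | COc1cc([C@H]2O[C@@H](c3ccc(OCc4ccccc4)c(OC)c3)[C@@H](CO[Si](C)(C)C(C)(C)C)[C@@H]2CO)ccc1OCc1ccccc1 | intermediate
19 | [(2S,3R,4R,5R)-2,5-bis[4-(benzyloxy)-3-methoxyphenyl]tetrahydrofuran-3,4-diyl]dimethanol | COc1cc([C@H]2O[C@@H](c3ccc(OCc4ccccc4)c(OC)c3)[C@@H](CO)[C@@H]2CO)ccc1OCc1ccccc1 | intermediate
20 | [(2S,3R,4R,5R)-2,5-bis(4-hydroxy-3-methoxyphenyl)tetrahydrofuran-3,4-diyl]dimethanol | COc1cc([C@H]2O[C@@H](c3ccc(O)c(OC)c3)[C@@H](CO)[C@@H]2CO)ccc1O | target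

**Step count**

Total steps: 14. Longest linear sequence: 13 (steps 1–4 and 6–14; step 5 is a one-step side branch).

**Steps most likely to fail, with fallbacks**

Step 11 (carbene insertion). 1,2-Hydride migration from C4 to the carbene carbon, or electrophilic attack of the carbene on the neighbouring C5 aryl ring, may outrun insertion; insertion may also replace the wrong diastereotopic benzylic hydrogen. The fallback keeps the C4 and C5 centres and the O1–C5 bond but brings C2 in as a carbonyl carbon; it sets out from alcohol 8 and comes back to the route at diol 19. Lemieux–Johnson cleavage of 8 (OsO4 cat., NaIO4, 2,6-lutidine) should give, by closure of the C5 hydroxyl onto the new aldehyde, the lactol (4R,5R)-5-Ar-4-(silyloxymethyl)tetrahydrofuran-2-ol F1. TEMPO/PhI(OAc)2 oxidises it to the cis-4,5-disubstituted γ-lactone F2, whose carbonyl carbon becomes C2 and whose α-carbon becomes C3. The lithium enolate of F2 (LiN(i-Pr)2, THF, −78 °C) takes monomeric formaldehyde on the face away from the C4 arm to give the 3,4-trans α-hydroxymethyl lactone F3, which is silylated (TBSCl, imidazole) to the bis-silyl lactone F4. [4-(Benzyloxy)-3-methoxyphenyl]lithium F5, made from 1-(benzyloxy)-4-bromo-2-methoxybenzene and n-BuLi at −78 °C, adds once to the lactone carbonyl to give the cyclic hemiketal F6. Et3SiH/BF3·OEt2 at −78 °C then reduces the derived 2-aryl oxocarbenium ion; hydride should enter on the ring face that carries the C3 arm (inside attack on the envelope with the C3 and C4 arms pseudoequatorial, as in C-aryl furanoside reductions), placing the new aryl group trans to C3 and cis to the C5 aryl group in the 3,4-bis(silyloxymethyl)tetrahydrofuran F7. Bu4NF removes both silyl groups to give 19.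

Step 6 (imidate etherification). Acid may ionise the electron-rich benzylic C–O bond of 8 (loss of configuration at C5) or loosen the silyl ether, and the imidate may rearrange to its amide before it alkylates the hindered hydroxyl. The fallback transfers the vanillyl-type group by acetal formation and regioselective reductive opening; it sets out from diol 7 and comes back at ether 11. Aldehyde 4 is converted (HC(OMe)3, PPTS cat., MeOH) into its dimethyl acetal F8, which transacetalises with 7 (camphorsulfonic acid cat., CH2Cl2) to the all-equatorial (2R,4R,5R)-5-allyl-2,4-diaryl-1,3-dioxane F9. i-Bu2AlH (CH2Cl2, −78 → 0 °C) coordinates the less hindered primary oxygen and opens the acetal on that side, as is known for p-alkoxybenzylidene acetals of 1,3-diols, leaving the benzyl-type ether on the secondary oxygen in the primary alcohol F10. TBSCl/imidazole then gives 11.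

Step 10 (diazo installation). C-Acylation of the β-branched ester enolate may be incomplete or give way to self-condensation, so that diazo transfer finds no activated site. The fallback builds the diazo group by azide transfer followed by phosphine-mediated azide-to-diazo conversion; it sets out from ester 14 and comes back at diazo ester 16. The potassium enolate of 14 (KN(SiMe3)2, THF, −78 °C) is treated with 2,4,6-triisopropylbenzenesulfonyl azide and then AcOH to give the α-azido ester F11 as a mixture of epimers at the azide-bearing carbon. N-Succinimidyl 3-(diphenylphosphanyl)propanoate in THF/H2O converts the azide into an acyl triazene, which NaHCO3 fragments to 16.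

**Further compounds**

F1 | step 11 | (4R,5R)-5-[4-(benzyloxy)-3-methoxyphenyl]-4-{[(tert-butyldimethylsilyl)oxy]methyl}tetrahydrofuran-2-ol (anomers) | OC1C[C@H](CO[Si](C)(C)C(C)(C)C)[C@H](c2ccc(OCc3ccccc3)c(OC)c2)O1
F2 | step 11 | (4R,5R)-5-[4-(benzyloxy)-3-methoxyphenyl]-4-{[(tert-butyldimethylsilyl)oxy]methyl}dihydrofuran-2(3H)-one | O=C1C[C@H](CO[Si](C)(C)C(C)(C)C)[C@H](c2ccc(OCc3ccccc3)c(OC)c2)O1
F3 | step 11 | (3R,4R,5R)-5-[4-(benzyloxy)-3-methoxyphenyl]-4-{[(tert-butyldimethylsilyl)oxy]methyl}-3-(hydroxymethyl)dihydrofuran-2(3H)-one | O=C1O[C@@H](c2ccc(OCc3ccccc3)c(OC)c2)[C@@H](CO[Si](C)(C)C(C)(C)C)[C@@H]1CO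
F4 | step 11 | (3R,4R,5R)-5-[4-(benzyloxy)-3-methoxyphenyl]-3,4-bis{[(tert-butyldimethylsilyl)oxy]methyl}dihydrofuran-2(3H)-one | O=C1O[C@@H](c2ccc(OCc3ccccc3)c(OC)c2)[C@@H](CO[Si](C)(C)C(C)(C)C)[C@@H]1CO[Si](C)(C)C(C)(C)C
F5 | step 11 | [4-(benzyloxy)-3-methoxyphenyl]lithium | [Li]c1ccc(OCc2ccccc2)c(OC)c1
F6 | step 11 | (3R,4R,5R)-2,5-bis[4-(benzyloxy)-3-methoxyphenyl]-3,4-bis{[(tert-butyldimethylsilyl)oxy]methyl}tetrahydrofuran-2-ol (anomers) | OC1(c2ccc(OCc3ccccc3)c(OC)c2)O[C@@H](c2ccc(OCc3ccccc3)c(OC)c2)[C@@H](CO[Si](C)(C)C(C)(C)C)[C@@H]1CO[Si](C)(C)C(C)(C)C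
F7 | step 11 | (2S,3R,4R,5R)-2,5-bis[4-(benzyloxy)-3-methoxyphenyl]-3,4-bis{[(tert-butyldimethylsilyl)oxy]methyl}tetrahydrofuran | COc1cc([C@H]2O[C@@H](c3ccc(OCc4ccccc4)c(OC)c3)[C@@H](CO[Si](C)(C)C(C)(C)C)[C@@H]2CO[Si](C)(C)C(C)(C)C)ccc1OCc1ccccc1
F8 | step 6 | 1-(benzyloxy)-4-(dimethoxymethyl)-2-methoxybenzene | COC(OC)c1ccc(OCc2ccccc2)c(OC)c1
F9 | step 6 | (2R,4R,5R)-2,4-bis[4-(benzyloxy)-3-methoxyphenyl]-5-(prop-2-en-1-yl)-1,3-dioxane | COc1cc([C@H]2O[C@@H](c3ccc(OCc4ccccc4)c(OC)c3)[C@@H](CO2)CC=C)ccc1OCc1ccccc1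
F10 | step 6 | (2R)-2-[(R)-[4-(benzyloxy)-3-methoxyphenyl]{[4-(benzyloxy)-3-methoxybenzyl]oxy}methyl]pent-4-en-1-ol | C=CC[C@H](CO)[C@@H](OCc1ccc(OCc2ccccc2)c(OC)c1)c1ccc(OCc2ccccc2)c(OC)c1
F11 | step 10 | methyl (3R,4R)-2-azido-4-[4-(benzyloxy)-3-methoxyphenyl]-4-{[4-(benzyloxy)-3-methoxybenzyl]oxy}-3-{[(tert-butyldimethylsilyl)oxy]methyl}butanoate (C2 epimers) | COC(=O)C(N=[N+]=[N-])[C@H](CO[Si](C)(C)C(C)(C)C)[C@@H](OCc1ccc(OCc2ccccc2)c(OC)c1)c1ccc(OCc2ccccc2)c(OC)c1
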